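**Strategy.** Everything rests on opening ring C of the flavanone at O1–C2 and C4–C4a, which turns the target into an aryl (E)-cinnamate. The feature exploited is that C4a of ring A is ortho to the O1-bearing C8a, and that O1 is β to the C4 carbonyl through C3 and C2. In the key step, iodine–lithium exchange at C4a of an ortho-iodoaryl 4-silyloxycinnamate triggers a 1,3 O→C acyl shift (C4–C4a), and the O1 phenoxide set free closes ring C by oxa-Michael addition to C2, without acid, so both geranyl groups survive. The precursor is a fully differentiated phloroglucinol ester; the (2S) enantiomer is then secured by kinetic resolution.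

Key step: step 7

Remark: geranyl stands for (2E)-3,7-dimethylocta-2,6-dien-1-yl and TIPS for triisopropylsilyl; commercial geraniol and geranyl bromide are assumed to be the pure E isomers.

**Step 1**
Reactants: 1 phloroglucinol (benzene-1,3,5-triol); 2 geranyl bromide
Product: 3 2-geranylbenzene-1,3,5-triol
Conditions: DBU (1 equiv), 1 in excess (3 equiv), THF, 0 °C to rt
Reagents that add atoms: none
Why: Base-mediated C-alkylation (SN2 at the primary allylic bromide) of the ambident phloroglucinol anion; the three ring carbons of 1 are equivalent, excess 1 suppresses dialkylation, and the E alkene is not touched.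

**Step 2**
Reactants: 3 2-geranylbenzene-1,3,5-triol
Product: 4 2-geranyl-5-(triisopropylsilyloxy)benzene-1,3-diol
Conditions: TIPSCl (1.0 equiv), imidazole, DMF, 0 °C
Reagents that add atoms: triisopropylsilyl chloride, CC(C)[Si](Cl)(C(C)C)C(C)C
Why: Silyl ether formation under steric control: the hydroxyl at C5 has two ring hydrogens as neighbours, whereas those at C1 and C3 are shielded by the geranyl chain, so one equivalent of the bulky chloride should go to O5.

**Step 3**
Reactants: 4 2-geranyl-5-(triisopropylsilyloxy)benzene-1,3-diol; 5 geraniol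
Product: 6 2-geranyl-3-(geranyloxy)-5-(triisopropylsilyloxy)phenol
Conditions: PPh3, DIAD, 5 (1.0 equiv), THF, 0 °C to rt
Reagents that add atoms: none
Why: Mitsunobu etherification (neutral, O-selective, SN2 at the primary allylic carbon with the E geometry kept); the two hydroxyls of 4 are equivalent by symmetry, so limiting geraniol should give the single mono-ether 6, with unreacted 4 recycled.

**Step 4**
Reactants: 6 2-geranyl-3-(geranyloxy)-5-(triisopropylsilyloxy)phenol
Product: 7 2-geranyl-3-(geranyloxy)-6-iodo-5-(triisopropylsilyloxy)phenol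
Conditions: I2 (1.0 equiv), NaHCO3, THF–H2O, 0 °C, dark
Reagents that add atoms: iodine, II
Why: Electrophilic aromatic iodination of the phenoxide, whose ring should react with iodine much faster than the trisubstituted alkenes; of the two open ring carbons, C6 ortho to the free hydroxyl is expected to be attacked, because the para carbon C4 is wedged between the geranyloxy and silyloxy groups.

**Step 5**
Reactants: 8 (E)-4-hydroxycinnamic acid
Product: 10 (E)-3-[4-(triisopropylsilyloxy)phenyl]prop-2-enoic acid, via silyl ester 9 (not isolated)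
Conditions: TIPSCl (2.2 equiv), imidazole, DMF, rt; then AcOH, THF–H2O, rt
Reagents that add atoms: triisopropylsilyl chloride, CC(C)[Si](Cl)(C(C)C)C(C)C
Why: Silylation of both the phenol and the acid, followed by selective hydrolysis of the far more labile silyl ester 9, which leaves the aryl silyl ether in place.

**Step 6**
Reactants: 7 2-geranyl-3-(geranyloxy)-6-iodo-5-(triisopropylsilyloxy)phenol; 10 (E)-3-[4-(triisopropylsilyloxy)phenyl]prop-2-enoic acid
Product: 11 2-geranyl-3-(geranyloxy)-6-iodo-5-(triisopropylsilyloxy)phenyl (E)-3-[4-(triisopropylsilyloxy)phenyl]prop-2-enoate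
Conditions: DIC, DMAP (cat.), CH2Cl2, 0 °C to rt
Reagents that add atoms: none
Why: Steglich esterification (carbodiimide activation, DMAP acyl transfer) should acylate the only free, hindered phenol under neutral conditions that leave the iodide, silyl ethers and alkenes untouched.

**Step 7 (key step)**
Reactants: 11 2-geranyl-3-(geranyloxy)-6-iodo-5-(triisopropylsilyloxy)phenyl (E)-3-[4-(triisopropylsilyloxy)phenyl]prop-2-enoate
Product: 14 racemic 8-geranyl-7-(geranyloxy)-5-(triisopropylsilyloxy)-2-[4-(triisopropylsilyloxy)phenyl]chroman-4-one, via aryllithium 12 (not isolated), via hydroxychalcone 13 (not isolated)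
Conditions: n-BuLi (1.05 equiv), THF, −100 to −78 °C, then 0 °C; then AcOH (1.1 equiv), NaOAc, EtOH, 60 °C
Reagents that add atoms: none
Why: n-BuLi should exchange the iodide at the carbon that becomes C4a faster than it adds to the ester, and aryllithium 12 then attacks its own ester carbonyl through a four-membered tetrahedral intermediate (1,3 O→C acyl shift), which forms C4–C4a and releases O1 as the lithium phenoxide. After buffering with AcOH and NaOAc, the 2'-hydroxychalcone 13 closes ring C by 6-endo-trig oxa-Michael addition of O1 to the β-carbon of the enone, which forms O1–C2. The closest known reaction types are the halogen–metal-exchange-induced anionic Fries rearrangement of ortho-haloaryl esters and the base-mediated chalcone–flavanone isomerisation. C2 is created in a reversible closure with no chiral element present, so 14 is expected as the racemate and the (2S) series is selected in step 8. The step needs 1,2-acyl transfer in preference to conjugate attack on the enoate or O→C silyl migration, which the hard aryllithium, the low temperature and the bulky triisopropylsilyl group should secure; it also needs closure through O1 alone, which the silyl cap on O5 and the geranyl-blocked second ortho carbon guarantee. No acid stronger than acetic acid is present, so the geranyl ether and the C-geranyl chain should survive.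

**Step 8**
Reactants: 14 racemic 8-geranyl-7-(geranyloxy)-5-(triisopropylsilyloxy)-2-[4-(triisopropylsilyloxy)phenyl]chroman-4-one
Product: 15 (2S)-8-geranyl-7-(geranyloxy)-5-(triisopropylsilyloxy)-2-[4-(triisopropylsilyloxy)phenyl]chroman-4-one
Conditions: RuCl(p-cymene)[(R,R)-TsDPEN] (1 mol%), HCO2H–Et3N, EtOAc, rt, stopped just past half conversion
Reagents that add atoms: none
Why: Asymmetric transfer hydrogenation used as a kinetic resolution (Noyori–Ikariya catalyst): the (R,R) complex delivers hydride to the carbonyl face that gives the 4R alcohol, which for the (2R) ketone is the favoured axial attack leading to the cis-(2R,4R)-flavan-4-ol, so the mismatched (2S) ketone 15 should be left behind, while isolated alkenes and silyl ethers are inert.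

**Step 9**
Reactants: 15 (2S)-8-geranyl-7-(geranyloxy)-5-(triisopropylsilyloxy)-2-[4-(triisopropylsilyloxy)phenyl]chroman-4-one
Product: 16 (2S)-8-geranyl-7-(geranyloxy)-5-hydroxy-2-(4-hydroxyphenyl)chroman-4-one (CNP0103685.1)
Conditions: TBAF, AcOH (1:1), THF, 0 °C
Reagents that add atoms: none
Why: Fluoride-mediated cleavage of both aryl silyl ethers; buffering with acetic acid keeps the medium from becoming basic, so ring C should not open by retro-oxa-Michael reaction and C2 keeps its configuration.

**Compound list**

1 | phloroglucinol (benzene-1,3,5-triol) | Oc1cc(O)cc(O)c1 | starting material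
2 | geranyl bromide | CC(C)=CCC/C(C)=C/CBr | starting material
3 | 2-geranylbenzene-1,3,5-triol | Oc1cc(O)c(C/C=C(\C)CCC=C(C)C)c(O)c1 | intermediate
4 | 2-geranyl-5-(triisopropylsilyloxy)benzene-1,3-diol | CC(C)[Si](Oc1cc(O)c(C/C=C(\C)CCC=C(C)C)c(O)c1)(C(C)C)C(C)C | intermediate
5 | geraniol | CC(C)=CCC/C(C)=C/CO | starting material
6 | 2-geranyl-3-(geranyloxy)-5-(triisopropylsilyloxy)phenol | CC(C)=CCC/C(C)=C/COc1cc(O[Si](C(C)C)(C(C)C)C(C)C)cc(O)c1C/C=C(\C)CCC=C(C)C | intermediate
7 | 2-geranyl-3-(geranyloxy)-6-iodo-5-(triisopropylsilyloxy)phenol | CC(C)=CCC/C(C)=C/COc1cc(O[Si](C(C)C)(C(C)C)C(C)C)c(I)c(O)c1C/C=C(\C)CCC=C(C)C | intermediate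
8 | (E)-4-hydroxycinnamic acid | OC(=O)/C=C/c1ccc(O)cc1 | starting material
9 | triisopropylsilyl (E)-3-[4-(triisopropylsilyloxy)phenyl]prop-2-enoate | CC(C)[Si](OC(=O)/C=C/c1ccc(O[Si](C(C)C)(C(C)C)C(C)C)cc1)(C(C)C)C(C)C | intermediate (not isolated)
10 | (E)-3-[4-(triisopropylsilyloxy)phenyl]prop-2-enoic acid | OC(=O)/C=C/c1ccc(O[Si](C(C)C)(C(C)C)C(C)C)cc1 | intermediate
11 | 2-geranyl-3-(geranyloxy)-6-iodo-5-(triisopropylsilyloxy)phenyl (E)-3-[4-(triisopropylsilyloxy)phenyl]prop-2-enoate | CC(C)=CCC/C(C)=C/COc1cc(O[Si](C(C)C)(C(C)C)C(C)C)c(I)c(OC(=O)/C=C/c2ccc(O[Si](C(C)C)(C(C)C)C(C)C)cc2)c1C/C=C(\C)CCC=C(C)C | intermediate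
12 | 6-lithio analogue of 11 (iodine replaced by lithium) | CC(C)=CCC/C(C)=C/COc1cc(O[Si](C(C)C)(C(C)C)C(C)C)c([Li])c(OC(=O)/C=C/c2ccc(O[Si](C(C)C)(C(C)C)C(C)C)cc2)c1C/C=C(\C)CCC=C(C)C | intermediate (not isolated)
13 | (E)-1-[3-geranyl-4-(geranyloxy)-2-hydroxy-6-(triisopropylsilyloxy)phenyl]-3-[4-(triisopropylsilyloxy)phenyl]prop-2-en-1-one | CC(C)=CCC/C(C)=C/COc1cc(O[Si](C(C)C)(C(C)C)C(C)C)c(C(=O)/C=C/c2ccc(O[Si](C(C)C)(C(C)C)C(C)C)cc2)c(O)c1C/C=C(\C)CCC=C(C)C | intermediate (not isolated)
14 | racemic 8-geranyl-7-(geranyloxy)-5-(triisopropylsilyloxy)-2-[4-(triisopropylsilyloxy)phenyl]chroman-4-one | CC(C)=CCC/C(C)=C/COc1cc(O[Si](C(C)C)(C(C)C)C(C)C)c2c(c1C/C=C(\C)CCC=C(C)C)OC(c1ccc(O[Si](C(C)C)(C(C)C)C(C)C)cc1)CC2=O | intermediate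
15 | (2S)-8-geranyl-7-(geranyloxy)-5-(triisopropylsilyloxy)-2-[4-(triisopropylsilyloxy)phenyl]chroman-4-one | CC(C)=CCC/C(C)=C/COc1cc(O[Si](C(C)C)(C(C)C)C(C)C)c2c(c1C/C=C(\C)CCC=C(C)C)O[C@H](c1ccc(O[Si](C(C)C)(C(C)C)C(C)C)cc1)CC2=O | intermediate
16 | (2S)-8-geranyl-7-(geranyloxy)-5-hydroxy-2-(4-hydroxyphenyl)chroman-4-one | CC(C)=CCC/C(C)=C/COc1cc(O)c2c(c1C/C=C(\C)CCC=C(C)C)O[C@H](c1ccc(O)cc1)CC2=O | target

**Step count and risks**

Total step count: 9. Longest linear sequence: 8 steps (steps 1, 2, 3, 4, 6, 7, 8, 9 from phloroglucinol); step 5 is the side branch.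

Steps most likely to fail:

1. **Step 7.** Addition of n-BuLi to the aryl ester or enoate may compete with iodine–lithium exchange, the aryllithium may attack the enoate in conjugate fashion, or ring closure may stop at the chalcone–flavanone equilibrium. The fallback sets out from 7 and 10 and comes back at 14; it replaces the intramolecular acyl shift by an intermolecular acylation with a softer aryl nucleophile. Acid 10 is converted with CDI and MeNHOMe·HCl into the Weinreb amide (E)-N-methoxy-N-methyl-3-[4-(triisopropylsilyloxy)phenyl]prop-2-enamide F1. Phenol 7 is deprotonated with MeMgCl and its iodide exchanged with iPrMgCl·LiCl, and the arylmagnesium is added once to F1 to give hydroxychalcone 13 after work-up. Compound 13 is isolated and closed separately with NaOAc in EtOH to give 14.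

2. **Step 4.** Iodonium transfer to the ortho-geranyl alkene followed by ring closure through the free hydroxyl (iodoetherification), or substitution at C4 in place of C6, may consume the phenol. The fallback sets out from 6 and comes back at 7; it replaces electrophilic substitution by directed ortho-metalation. Compound 6 is capped with MOMCl and iPr2NEt as 2-geranyl-1-(geranyloxy)-3-(methoxymethoxy)-5-(triisopropylsilyloxy)benzene F2. This is lithiated with n-BuLi and TMEDA in THF at the only open carbon ortho to the acetal and quenched with I2 at −78 °C to give 2-geranyl-1-(geranyloxy)-4-iodo-3-(methoxymethoxy)-5-(triisopropylsilyloxy)benzene F3. The acetal is then removed with ZnBr2 and n-PrSH in CH2Cl2 at 0 °C to give 7.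

3. **Step 8.** Hydride transfer may be slow or poorly discriminating because the C4 carbonyl sits beside the bulky 5-silyloxy group, so that both enantiomers are reduced at similar rates. The fallback sets out from hydroxychalcone 13 (isolated by working up step 7 after the AcOH quench at 0 °C) and comes back at 15; it replaces resolution by catalytic asymmetric ring closure. Compound 13 is cyclised by intramolecular oxa-Michael addition under a cinchona-alkaloid-derived bifunctional thiourea in toluene at low temperature, with the pseudoenantiomer of the catalyst chosen for the (2S) product, to give 15 directly. This fallback makes no compound outside the list (F0).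

**Further compounds**

F1 | step 7 | (E)-N-methoxy-N-methyl-3-[4-(triisopropylsilyloxy)phenyl]prop-2-enamide | CON(C)C(=O)/C=C/c1ccc(O[Si](C(C)C)(C(C)C)C(C)C)cc1
F2 | step 4 | 2-geranyl-1-(geranyloxy)-3-(methoxymethoxy)-5-(triisopropylsilyloxy)benzene | CC(C)=CCC/C(C)=C/COc1cc(O[Si](C(C)C)(C(C)C)C(C)C)cc(OCOC)c1C/C=C(\C)CCC=C(C)C
F3 | step 4 | 2-geranyl-1-(geranyloxy)-4-iodo-3-(methoxymethoxy)-5-(triisopropylsilyloxy)benzene | CC(C)=CCC/C(C)=C/COc1cc(O[Si](C(C)C)(C(C)C)C(C)C)c(I)c(OCOC)c1C/C=C(\C)CCC=C(C)C
F0 | step 8 | none | none
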